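**Plan**

- Retrosynthesis (labdane numbering throughout): cut C12–C13 (B-alkyl coupling with an E-enol triflate) and C11–C12 (methylenation). Take the C6 and C8 oxygens back to a Δ6 silyl enol ether, then cut C5–C10 and C8–C9 together. Cut the open chain at C1–C10 (same enol triflate), C7=C8 (aldol condensation) and C3–C4 (conjugate allylation of mesityl oxide).
- Enabling feature: ring B (C5–C10) carries oxygen at C6 and has the quaternary C10 flanked by C5 and C9, and ring A spans C10 and C5 through C1–C4. This is the retron of an intramolecular [4+2] between a C5=C6(OSi)–C7=C8 silyloxydiene and the (E)-enal C9=C10 (formyl carbon = C11).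
- Forward: the chain is joined in the order C3–C4, C7=C8, C1–C10. Rings A and B then close in one step, ring B is taken to the Δ7-6-one, the 7,8-epoxide and the 6,8-diol, and the side chain is completed last.
- Stereochemistry: C5, C9 and C10 come from the catalyst-controlled endo cycloaddition of the E-enal onto the (Z,E)-diene. C8 comes from epoxidation anti to the C10 methyl, C6 from a thermodynamic dissolving-metal reduction, and 13E from the stereodefined enol triflate.

Key step: step 9

Assumption: the facial sense of the oxazaborolidinium ion is taken from its formyl C–H···O binding model (aldehyde bound anti to the alkene, s-trans enal), under which the (S)-catalyst leaves the C9 Re / C10 Si face open.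

**Route**

Step 1
Reactants: 1 methyl acetoacetate
Product: 2 methyl (2E)-3-(trifluoromethylsulfonyloxy)but-2-enoate
Conditions: Tf2O, aq. Me4NOH, hexanes, 0 °C → rt
Reagents that add atoms: trifluoromethanesulfonic anhydride, O=S(=O)(OS(=O)(=O)C(F)(F)F)C(F)(F)F
Why: Schotten–Baumann-type O-triflation of the β-keto ester enolate; with the non-chelating tetramethylammonium counter-ion the enolate reacts from its extended form, so the triflate should end up trans to the ester (E), whereas a lithium chelate would give Z.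

Step 2
Reactants: 3 mesityl oxide (4-methylpent-3-en-2-one); 4 allyltrimethylsilane
Product: 5 4,4-dimethylhept-6-en-2-one
Conditions: TiCl4, CH2Cl2, −78 °C; then H2O
Reagents that add atoms: none
Why: Hosomi–Sakurai conjugate allylation; the TiCl4-bound enone is attacked at its β,β-disubstituted carbon by the γ-carbon of the allylsilane and the β-silyl cation loses silicon, which creates the quaternary carbon (future C4) with its gem-dimethyl group.

Step 3
Reactants: 5 4,4-dimethylhept-6-en-2-one; 6 acetaldehyde
Product: 7 2-hydroxy-6,6-dimethylnon-8-en-4-one (racemic carbinol, removed in step 4)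
Conditions: LiN(i-Pr)2, THF, −78 °C; then 6, −78 °C; aq. NH4Cl
Reagents that add atoms: none
Why: Directed aldol addition; kinetic deprotonation occurs at the methyl group because the other α-carbon is neopentylic, and the lithium enolate adds to acetaldehyde.

Step 4
Reactants: 7 2-hydroxy-6,6-dimethylnon-8-en-4-one
Product: 9 (2E)-6,6-dimethylnona-2,8-dien-4-one, via mesylate 8 (not isolated)
Conditions: MsCl, Et3N, CH2Cl2, 0 °C; then DBU, rt
Reagents that add atoms: none
Why: Mesylation followed by E1cB elimination completes the aldol condensation and should give the conjugated enone as the thermodynamically preferred E isomer.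

Step 5
Reactants: 9 (2E)-6,6-dimethylnona-2,8-dien-4-one
Product: 10 tert-butyl{[(2E,4Z)-6,6-dimethylnona-2,4,8-trien-4-yl]oxy}dimethylsilane
Conditions: TBSOTf, Et3N, CH2Cl2, −78 → 0 °C
Reagents that add atoms: tert-butyldimethylsilyl trifluoromethanesulfonate, CC(C)(C)[Si](C)(C)OS(=O)(=O)C(F)(F)F
Why: Soft enolisation (O-silylation, then deprotonation of the α′-methylene by Et3N) gives the cross-conjugated 2-silyloxydiene; the Z enol ether should form because the quaternary carbon avoids allylic strain with the propenyl group.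

Step 6
Reactants: 10 tert-butyl{[(2E,4Z)-6,6-dimethylnona-2,4,8-trien-4-yl]oxy}dimethylsilane; 2 methyl (2E)-3-(trifluoromethylsulfonyloxy)but-2-enoate
Product: 12 methyl (2E,8Z,10E)-9-(tert-butyldimethylsilyloxy)-3,7,7-trimethyldodeca-2,8,10-trienoate, via alkylborane 11 (not isolated)
Conditions: 9-BBN (1.1 equiv), THF, 0 °C → rt; then 2, PdCl2(dppf) (5 mol %), K3PO4 (3 M aq.), DMF, rt
Reagents that add atoms: none
Why: 9-BBN adds anti-Markovnikov to the only monosubstituted alkene, and the B-alkyl Suzuki–Miyaura coupling (oxidative addition, transmetalation of the borate, reductive elimination) proceeds with retention at the enol triflate, so the E-trisubstituted enoate (future C9=C10 with C20) should result.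

Step 7
Reactants: 12 methyl (2E,8Z,10E)-9-(tert-butyldimethylsilyloxy)-3,7,7-trimethyldodeca-2,8,10-trienoate
Product: 13 (2E,8Z,10E)-9-(tert-butyldimethylsilyloxy)-3,7,7-trimethyldodeca-2,8,10-trien-1-ol
Conditions: i-Bu2AlH (2.2 equiv), CH2Cl2, −78 °C; aq. potassium sodium tartrate
Reagents that add atoms: none
Why: 1,2-Reduction of the α,β-unsaturated ester by the aluminium hydride gives the allylic alcohol; the silyl dienol ether is inert to the hydride.

Step 8
Reactants: 13 (2E,8Z,10E)-9-(tert-butyldimethylsilyloxy)-3,7,7-trimethyldodeca-2,8,10-trien-1-ol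
Product: 14 (2E,8Z,10E)-9-(tert-butyldimethylsilyloxy)-3,7,7-trimethyldodeca-2,8,10-trienal
Conditions: MnO2, CH2Cl2, rt
Reagents that add atoms: none
Why: Heterogeneous MnO2 oxidation is selective for the allylic alcohol, neutral, should not isomerise the E-enal and leaves the silyl dienol ether intact.

Step 9
Reactants: 14 (2E,8Z,10E)-9-(tert-butyldimethylsilyloxy)-3,7,7-trimethyldodeca-2,8,10-trienal
Product: 15 (5R,8R,9R,10R)-6-(tert-butyldimethylsilyloxy)-12,13,14,15,16-pentanorlabd-6-en-11-al (the 6-silyloxy-ent-drim-6-en-11-al; formyl, C8 methyl and C10 methyl mutually cis, trans ring fusion)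
Conditions: (S)-3,3-diphenyl-1-(2-methylphenyl)tetrahydro-1H,3H-pyrrolo[1,2-c][1,3,2]oxazaborole (20 mol %), Tf2NH (17 mol %), CH2Cl2, −78 → −40 °C; then Et3N
Reagents that add atoms: none
Why: The boron of the Tf2NH-activated oxazaborolidinium ion binds the formyl oxygen of the E-enal and lowers its LUMO, and the silyloxydiene adds in a concerted, asynchronous, suprafacial [4+2] in which the bond from the nucleophilic diene terminus C5 to the enal β-carbon C10 leads and C8–C9 follows. The closest known reaction type is the Lewis-acid- or oxazaborolidinium-catalysed intramolecular Diels–Alder reaction of deca-2,7,9-trienals to trans-fused octalins. Ring B closes as the cyclohexene of the cycloaddition itself (C5–C10, leaving the C6=C7 silyl enol ether), and ring A closes through the four-carbon tether C1–C4 that links C10 to C5 in a chair-like arrangement with the tether exo. The cis relation of formyl and C10 methyl is fixed by the E-enal, the cis relation of C5–H and C8–H by the (Z,E)-diene, the trans C5/C10 fusion and the cis relation of formyl and C8 methyl by the endo-formyl transition state, and the absolute sense (attack on the C9 Re / C10 Si face) by the phenyl group of the (S)-catalyst that shields the other face. The step needs endo over exo, one enal face, and cycloaddition over Mukaiyama–Michael interception or loss of silicon; the E-enal with the tether trans to formyl, the gem-dimethyl group at C4 (folded conformer), the bulky silyl ether and a slight deficit of Tf2NH relative to the oxazaborolidine should secure these.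

Step 10
Reactants: 15 (5R,8R,9R,10R)-6-(tert-butyldimethylsilyloxy)-12,13,14,15,16-pentanorlabd-6-en-11-al
Product: 16 (5R,8S,9R,10S)-6-(tert-butyldimethylsilyloxy)-13,14,15,16-tetranorlabda-6,11-diene
Conditions: Ph3PCH3Br, KOt-Bu, THF, 0 °C → rt
Reagents that add atoms: methyltriphenylphosphonium bromide, C[P+](c1ccccc1)(c1ccccc1)c1ccccc1.[Br-]
Why: Wittig methylenation of the hindered but reactive aldehyde adds C12; the C9 substituent is already equatorial, so the basic ylide should not erode C9, and the silyl enol ether is stable to base.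

Step 11
Reactants: 16 (5R,8S,9R,10S)-6-(tert-butyldimethylsilyloxy)-13,14,15,16-tetranorlabda-6,11-diene
Product: 17 (5R,9R,10S)-13,14,15,16-tetranorlabda-7,11-dien-6-one
Conditions: Pd(OAc)2 (1.1 equiv), MeCN, rt → 40 °C
Reagents that add atoms: none
Why: Saegusa–Ito oxidation; the silyl enol ether transmetalates to a C7-bound divalent palladium enolate and β-hydride elimination of the C8 hydrogen gives the Δ7 enone, which removes the C8 stereocentre on purpose.

Step 12
Reactants: 17 (5R,9R,10S)-13,14,15,16-tetranorlabda-7,11-dien-6-one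
Product: 18 (5R,7R,8R,9S,10S)-7,8-epoxy-13,14,15,16-tetranorlabd-11-en-6-one (oxirane trans to the C10 methyl)
Conditions: 30% aq. H2O2 (5 equiv), NaOH (0.5 equiv), MeOH, 0 °C
Reagents that add atoms: hydrogen peroxide, OO
Why: Weitz–Scheffer nucleophilic epoxidation; hydroperoxide should add to C8 on the face opposite the axial C10 methyl (syn to the small C9 hydrogen) and the enolate closes the oxirane on that face, which sets C8, while the excess of H2O2 over NaOH keeps the medium at the weakly basic hydroperoxide ion and limits dienolate formation at C9.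

Step 13
Reactants: 18 (5R,7R,8R,9S,10S)-7,8-epoxy-13,14,15,16-tetranorlabd-11-en-6-one
Product: 20 (5R,6R,8S,9S,10R)-13,14,15,16-tetranorlabd-11-ene-6,8-diol, via hydroxy ketone 19 (not isolated)
Conditions: Li, NH3 (l)/THF, EtOH, −78 → −33 °C; then NH4Cl
Reagents that add atoms: none
Why: Dissolving-metal reduction; the ketyl of the α,β-epoxy ketone cleaves the C7–O bond to the enolate of the β-hydroxy ketone, ethanol reprotonates it, and the second ketyl/carbanion is protonated to the thermodynamically preferred equatorial C6 carbinol (trans to the C10 methyl, cis to the C8 hydroxyl), while the isolated vinyl group and the tertiary alcohol should not be reduced.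

Step 14
Reactants: 20 (5R,6R,8S,9S,10R)-13,14,15,16-tetranorlabd-11-ene-6,8-diol; 2 methyl (2E)-3-(trifluoromethylsulfonyloxy)but-2-enoate
Product: 22 methyl (5R,6R,8S,9S,10R,13E)-6,8-dihydroxylabd-13-en-15-oate, via alkylborane 21 (not isolated)
Conditions: 9-BBN (3.5 equiv), THF, rt → 50 °C; then 2, PdCl2(dppf) (10 mol %), AsPh3, K3PO4 (3 M aq.), DMF, rt
Reagents that add atoms: none
Why: Hydroboration of the terminal vinyl group places boron on C12, and the stereoretentive B-alkyl Suzuki–Miyaura coupling with the E-enol triflate forms C12–C13 and delivers the 13E enoate directly; the excess 9-BBN takes up the two hindered hydroxyls as borinates that are hydrolysed in the aqueous base.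

**Compound list**

1 | methyl acetoacetate | COC(=O)CC(C)=O | starting material
2 | methyl (2E)-3-(trifluoromethylsulfonyloxy)but-2-enoate | COC(=O)/C=C(\C)OS(=O)(=O)C(F)(F)F | intermediate
3 | mesityl oxide | CC(C)=CC(C)=O | starting material
4 | allyltrimethylsilane | C=CC[Si](C)(C)C | starting material
5 | 4,4-dimethylhept-6-en-2-one | CC(=O)CC(C)(C)CC=C | intermediate
6 | acetaldehyde | CC=O | starting material
7 | 2-hydroxy-6,6-dimethylnon-8-en-4-one (racemic) | CC(O)CC(=O)CC(C)(C)CC=C | intermediate
8 | 6,6-dimethyl-4-oxonon-8-en-2-yl methanesulfonate (racemic) | CC(OS(C)(=O)=O)CC(=O)CC(C)(C)CC=C | intermediate (not isolated)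
9 | (2E)-6,6-dimethylnona-2,8-dien-4-one | C/C=C/C(=O)CC(C)(C)CC=C | intermediate
10 | tert-butyl{[(2E,4Z)-6,6-dimethylnona-2,4,8-trien-4-yl]oxy}dimethylsilane | C=CCC(C)(C)/C=C(\O[Si](C)(C)C(C)(C)C)/C=C/C | intermediate
11 | 9-[(5Z,7E)-6-(tert-butyldimethylsilyloxy)-4,4-dimethylnona-5,7-dien-1-yl]-9-borabicyclo[3.3.1]nonane | B1(CCCC(C)(C)/C=C(\O[Si](C)(C)C(C)(C)C)/C=C/C)C2CCCC1CCC2 | intermediate (not isolated)
12 | methyl (2E,8Z,10E)-9-(tert-butyldimethylsilyloxy)-3,7,7-trimethyldodeca-2,8,10-trienoate | COC(=O)/C=C(\C)CCCC(C)(C)/C=C(\O[Si](C)(C)C(C)(C)C)/C=C/C | intermediate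
13 | (2E,8Z,10E)-9-(tert-butyldimethylsilyloxy)-3,7,7-trimethyldodeca-2,8,10-trien-1-ol | OC/C=C(\C)CCCC(C)(C)/C=C(\O[Si](C)(C)C(C)(C)C)/C=C/C | intermediate
14 | (2E,8Z,10E)-9-(tert-butyldimethylsilyloxy)-3,7,7-trimethyldodeca-2,8,10-trienal | O=C/C=C(\C)CCCC(C)(C)/C=C(\O[Si](C)(C)C(C)(C)C)/C=C/C | intermediate
15 | (5R,8R,9R,10R)-6-(tert-butyldimethylsilyloxy)-12,13,14,15,16-pentanorlabd-6-en-11-al | O=C[C@H]1[C@]2(C)CCCC(C)(C)[C@H]2C(O[Si](C)(C)C(C)(C)C)=C[C@H]1C | intermediate
16 | (5R,8S,9R,10S)-6-(tert-butyldimethylsilyloxy)-13,14,15,16-tetranorlabda-6,11-diene | C=C[C@H]1[C@]2(C)CCCC(C)(C)[C@H]2C(O[Si](C)(C)C(C)(C)C)=C[C@H]1C | intermediate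
17 | (5R,9R,10S)-13,14,15,16-tetranorlabda-7,11-dien-6-one | C=C[C@H]1[C@]2(C)CCCC(C)(C)[C@H]2C(=O)C=C1C | intermediate
18 | (5R,7R,8R,9S,10S)-7,8-epoxy-13,14,15,16-tetranorlabd-11-en-6-one | C=C[C@H]1[C@]2(C)CCCC(C)(C)[C@H]2C(=O)[C@@H]3O[C@@]31C | intermediate
19 | (5R,8S,9S,10S)-8-hydroxy-13,14,15,16-tetranorlabd-11-en-6-one | C=C[C@H]1[C@]2(C)CCCC(C)(C)[C@H]2C(=O)C[C@]1(C)O | intermediate (not isolated)
20 | (5R,6R,8S,9S,10R)-13,14,15,16-tetranorlabd-11-ene-6,8-diol | C=C[C@H]1[C@]2(C)CCCC(C)(C)[C@H]2[C@H](O)C[C@]1(C)O | intermediate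
21 | 9-[(5R,6R,8S,9S,10R)-6,8-dihydroxy-13,14,15,16-tetranorlabdan-12-yl]-9-borabicyclo[3.3.1]nonane | B1(CC[C@H]2[C@]3(C)CCCC(C)(C)[C@H]3[C@H](O)C[C@]2(C)O)C4CCCC1CCC4 | intermediate (not isolated)
22 | methyl (5R,6R,8S,9S,10R,13E)-6,8-dihydroxylabd-13-en-15-oate (CNP0289884.1) | COC(=O)/C=C(\C)CC[C@H]1[C@]2(C)CCCC(C)(C)[C@H]2[C@H](O)C[C@]1(C)O | target

**Count**

Total: 14 steps. Longest linear sequence: 13 steps (steps 2–14, mesityl oxide to 22); step 1 is a one-step side branch whose product is used twice.

**Steps most likely to fail**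

1. Step 9. The bulky cationic catalyst may activate the β,β-disubstituted enal too weakly, so that loss of the silyl group or collapse after the first C5–C10 bond (Mukaiyama–Michael product) outruns ring closure, or the two enal faces may be poorly differentiated. The fallback sets out from 14 and returns at 17. Compound 14 is cyclised with the achiral Lewis acid Me2AlCl (CH2Cl2, −78 → −20 °C), which should give the same endo, trans-fused adduct as a racemate, that is 15 together with its mirror-image aldehyde ent-15 F1. Methylenation and Pd(OAc)2 oxidation as in steps 10 and 11 then carry the pair on to 16 with the mirror-image diene ent-16 F2 and to 17 with the mirror-image enone ent-17 F3. The robust, UV-active enone is resolved by preparative chromatography on a chiral stationary phase (cellulose tris(3,5-dimethylphenylcarbamate)), and the (5R,9R,10S) enantiomer continues as 17.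

2. Step 12. Deprotonation at the doubly allylic C9–H (γ to the ketone) may move the double bonds into conjugation with the vinyl group before hydroperoxide adds to the hindered β-carbon, and facial selectivity at C8 may be incomplete. The fallback sets out from 15 and returns at 22; it saturates the side chain before the enone is made.
 - Wittig reaction of 15 with Ph3P=CHC(O)CH3 (toluene, 90 °C) should give the side-chain enone (11E)-6-(tert-butyldimethylsilyloxy)-14,15-dinorlabda-6,11-dien-13-one F4.
 - Conjugate reduction with [(Ph3P)CuH]6 in wet benzene gives the saturated methyl ketone F5.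
 - Pd(OAc)2 in MeCN gives the enedione F6.
 - Ethylene glycol with pyridinium p-toluenesulfonate in refluxing benzene ketalises only the unhindered saturated ketone to the dioxolane F7.
 - H2O2/NaOH gives the 7,8-epoxy ketone F8, now without a doubly allylic hydrogen.
 - Li/NH3/EtOH reduces it through the hydroxy ketone F9 to the diol ketal F10.
 - Aqueous acetic acid releases the 6,8-dihydroxy methyl ketone F11.
 - Horner–Wadsworth–Emmons olefination with trimethyl phosphonoacetate and NaH in THF gives 22; the E isomer is expected to predominate and would be separated from the Z isomer by chromatography.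

3. Step 14. 9-BBN may be consumed by the two hydroxyls faster than it adds to the hindered vinyl group, or the borinate esters may slow transmetalation, so that hydroboration or coupling stays incomplete. The fallback sets out from 20 and returns at 22. Both hydroxyls are masked with TMSOTf and 2,6-lutidine (CH2Cl2, −78 °C) as the bis(trimethylsilyl) ether F12. Hydroboration with 9-BBN (1.5 equiv) gives the alkylborane F13, and coupling with 2 under the conditions of step 14 gives the bis(trimethylsilyl) ether of the target F14. Citric acid in aqueous methanol then removes both silyl groups to give 22.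

**Further compounds**

F1 | step 9 | ent-15, (5S,8S,9S,10S)-6-(tert-butyldimethylsilyloxy)-12,13,14,15,16-pentanorlabd-6-en-11-al | O=C[C@@H]1[C@@]2(C)CCCC(C)(C)[C@@H]2C(O[Si](C)(C)C(C)(C)C)=C[C@@H]1C
F2 | step 9 | ent-16, (5S,8R,9S,10R)-6-(tert-butyldimethylsilyloxy)-13,14,15,16-tetranorlabda-6,11-diene | C=C[C@@H]1[C@@]2(C)CCCC(C)(C)[C@@H]2C(O[Si](C)(C)C(C)(C)C)=C[C@@H]1C
F3 | step 9 | ent-17, (5S,9S,10R)-13,14,15,16-tetranorlabda-7,11-dien-6-one | C=C[C@@H]1[C@@]2(C)CCCC(C)(C)[C@@H]2C(=O)C=C1C
F4 | step 12 | (5R,8S,9R,10S,11E)-6-(tert-butyldimethylsilyloxy)-14,15-dinorlabda-6,11-dien-13-one | CC(=O)/C=C/[C@H]1[C@]2(C)CCCC(C)(C)[C@H]2C(O[Si](C)(C)C(C)(C)C)=C[C@H]1C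
F5 | step 12 | (5R,8S,9R,10S)-6-(tert-butyldimethylsilyloxy)-14,15-dinorlabd-6-en-13-one | CC(=O)CC[C@H]1[C@]2(C)CCCC(C)(C)[C@H]2C(O[Si](C)(C)C(C)(C)C)=C[C@H]1C
F6 | step 12 | (5R,9R,10S)-14,15-dinorlabd-7-ene-6,13-dione | CC(=O)CC[C@H]1[C@]2(C)CCCC(C)(C)[C@H]2C(=O)C=C1C
F7 | step 12 | (5R,9R,10S)-13,13-(ethylenedioxy)-14,15-dinorlabd-7-en-6-one | CC1(CC[C@H]2[C@]3(C)CCCC(C)(C)[C@H]3C(=O)C=C2C)OCCO1
F8 | step 12 | (5R,7R,8R,9S,10S)-7,8-epoxy-13,13-(ethylenedioxy)-14,15-dinorlabdan-6-one | CC1(CC[C@H]2[C@]3(C)CCCC(C)(C)[C@H]3C(=O)[C@@H]4O[C@@]42C)OCCO1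
F9 | step 12 | (5R,8S,9S,10S)-13,13-(ethylenedioxy)-8-hydroxy-14,15-dinorlabdan-6-one | CC1(CC[C@H]2[C@]3(C)CCCC(C)(C)[C@H]3C(=O)C[C@]2(C)O)OCCO1
F10 | step 12 | (5R,6R,8S,9S,10R)-13,13-(ethylenedioxy)-14,15-dinorlabdane-6,8-diol | CC1(CC[C@H]2[C@]3(C)CCCC(C)(C)[C@H]3[C@H](O)C[C@]2(C)O)OCCO1
F11 | step 12 | (5R,6R,8S,9S,10R)-6,8-dihydroxy-14,15-dinorlabdan-13-one | CC(=O)CC[C@H]1[C@]2(C)CCCC(C)(C)[C@H]2[C@H](O)C[C@]1(C)O
F12 | step 14 | (5R,6R,8S,9S,10R)-6,8-bis(trimethylsilyloxy)-13,14,15,16-tetranorlabd-11-ene | C=C[C@H]1[C@]2(C)CCCC(C)(C)[C@H]2[C@H](O[Si](C)(C)C)C[C@]1(C)O[Si](C)(C)C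
F13 | step 14 | 9-[(5R,6R,8S,9S,10R)-6,8-bis(trimethylsilyloxy)-13,14,15,16-tetranorlabdan-12-yl]-9-borabicyclo[3.3.1]nonane | B1(CC[C@H]2[C@]3(C)CCCC(C)(C)[C@H]3[C@H](O[Si](C)(C)C)C[C@]2(C)O[Si](C)(C)C)C4CCCC1CCC4
F14 | step 14 | methyl (5R,6R,8S,9S,10R,13E)-6,8-bis(trimethylsilyloxy)labd-13-en-15-oate | COC(=O)/C=C(\C)CC[C@H]1[C@]2(C)CCCC(C)(C)[C@H]2[C@H](O[Si](C)(C)C)C[C@]1(C)O[Si](C)(C)C
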